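The runs were computed for substances that don't exist; noise was put on by code.

Target grows here as substrate meets dissolved reagent, and that reagent has to enter from the gas while substrate consumes it.

| setting | north | east | flask |
|---|---|---|---|
| substrate | 0.25 M | 0.38 M | 0.25 M |
| gas | 21 mM (held) | 21 mM (held) | 21 mM (held) |
| remark | the very flask that is asked about, followed so far | run made earlier |  |
| time |  |  | 40 min |

- north (time / min: target / %, substrate / %): 0.667: 0, 100.3; 1.50: 0.7, 99.4; 3.00: 1.0, 98.7; 5.00: 2.5, 97.4
- east (time / min: target / %, substrate / %): 2.50: 0.5, 99.1; 5.00: 2.5, 97.7; 12.0: 6.3, 92.3; 30.0: 16.0, 81.6

(readings scatter by 0.3 percentage points)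

- at the start none of reagent is dissolved
- the numbers in the tables scatter by 0.3 percentage points (one standard deviation)
- reactions considered so far: substrate + reagent <-> target; target <-> isomer of the product; gas <-> reagent

- how much target there is at 40 min, in percent of the substrate charged
- the change that raises the amount of target at 40 min, in percent of the substrate charged most ("none" if none brings more than 2 percentage points) (violet / teal / none)
- amount of target at 40 min, in percent of the substrate charged, after violet

- violet: doubling the transfer coefficient of the gas, all else as stated
- teal: doubling the saturation concentration of gas, all else as stated

Write the reagent's balance: uptake, proportional to the gap below saturation, equals use, proportional to substrate times reagent. So substrate falls pseudo-first-order, with a fractional rate k' that follows the reagent, and east over 30.0 min reads 0.00678 min⁻¹. With reagent saturated in both runs, north would share that k'. With a fixed uptake, north's k' would be larger by the substrate ratio, 1.52. Subtract isomer, which is east's balance gap of 2.40% scaled by time squared to 4.27%, and you bracket target between 19.5% and 29.5%.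

To tighten it, take the depletion share s, the fraction by which reagent stands below saturation in north. North's substrate loss over east's, both read at 5.00 min, is 1.13, which places s at 25.1%. That is loose, since target reads level there. Still, I commit to 22.1%. Violet multiplies k' by 1.14, giving about 25.3%; teal doubles the reagent, giving about 37.3%, so I choose teal.

The forecast says 19.5%, teal, and 20.5% after violet, with “reagent close to saturation”. Its figure sits at my lower edge, by its own route.

The flask gives 21.9%, teal, and 24.5% after violet.

    substrate + reagent ⇌ target (K = 120 M⁻¹, k = 0.540 M⁻¹ min⁻¹)
    target ⇌ isomer of the product (K = 0.480, k = 0.0150 min⁻¹)
    gas ⇌ reagent, rate k3*(csat - [reagent]) (kL = 0.390 min⁻¹)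

Teal gains 16 percentage points, more than violet's 2.6 points, and the forecast held within its margin. At 40.0 min this flask holds 0.0172 M of reagent, a shortfall of 18.2%, less than s, with 73% of substrate left. The same charge read at 10 min is the neighbouring flask, where s predicts 15.7 mM of reagent. That flask holds 0.0158 M.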